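**The question.** How much D stands beside X in birch at 30 min, at 2.0 h and at 10 h? Birch has been followed for 50.0 min, and its D readings lie within 1.5 percentage points of zero, so we turn to alder, which has the same cZ and cG but half the cE.

| flask | Z | E | G | remark | time |
|---|---|---|---|---|---|
| birch | 1.4 M | 1.12 M | 1.68 M | the very flask that is asked about, followed so far |  |
| alder | 1.4 M | 0.56 M | 1.68 M | run made earlier |  |
| flask | 1.4 M | 1.12 M | 1.68 M |  | 10 h |

birch run (percent of the Z charged)

| time / min | D / % | X / % |
|---|---|---|
| 4.00 | 0 | 0 |
| 8.00 | 1 | 3 |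
| 15.0 | 0 | 3 |
| 25.0 | 0 | 4 |
| 50.0 | 0 | 2 |

alder run (percent of the Z charged)

| time / h | D / % | X / % |
|---|---|---|
| 0.667 | 0 | 3 |
| 2.00 | 0 | 8 |
| 3.00 | 0 | 16 |
| 5.00 | 0 | 20 |
| 8.00 | 2 | 30 |

(readings scatter by 1.5 percentage points)

- ratio of D to X at 30 min
- ratio of D to X at 2.0 h
- ratio of D to X at 10 h
- which of D and X there is more of at 10 h

**Same pace.** Alder's X, drawn straight through its 30% at 8.00 h, stands at 3.12% at 50.0 min, and birch reads 2% there, a gap within the scatter of 1.5 points. So the extra E shows no speed-up of X. We therefore reckon that the two flasks differ in how D and X share the product, not in pace: D and X grow side by side, their ratio steady in time and proportional to cE.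

**The split.** A line through the origin of D against X in alder has the slope 0.0368. Dividing by alder's cE gives 0.0658 M⁻¹, our split (a selectivity factor): D made per X made, for each molar of E, with cG charged at 1.68 M. One nonzero reading of D carries it, 2%, so it is rough. Alder's early zeros don't oppose it: at 5.00 h the slope asks for 0.737% of D, less than the scatter. For birch we commit to 0.0737 at every time, with X ahead.

**The forecast.** It gives 0.008, 0.03 and 0.13, with X leading: "This late appearance suggests D forms from X". Its ratio climbs, from below ours to above it.

**The flask.** The ratios are 0.0851, 0.0872 and 0.0973, and X leads.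

    Z → J (k = 0.0519 h⁻¹)
    E + J → D (k = 10.4 M⁻¹ h⁻¹)
    G + J → X (k = 82.1 M⁻¹ h⁻¹)
    J → Q (k = 10.1 h⁻¹)

At 10.0 h the flask holds 3.33% of D and 34.2% of X, with 59.5% of Z still there. Our 0.0737 on that X gives 2.52% of D, less than the flask holds.

**Less E.** In a neighbour flask with 0.45 M of E, its other charges as in birch, the split gives 0.0296; the computed ratios there are 0.0342 at 30 min and 0.0394 at 10 h.

The data stem from a simulated flask with constants of no real substance.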